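In Sunday's run the right-handed substrate stood at 50% at the last reading, more than the 20% of left-handed substrate, and from 0.833 d on neither moved beyond the scatter: a kinetic resolution that stopped early.

common to all: free catalyst 0.10 mM
- Sunday's: left-handed substrate 0.10 M; right-handed substrate 0.10 M; partner 0.15 M; run made earlier
- Saturday's: left-handed substrate 0.10 M; right-handed substrate 0.10 M; partner 0.24 M; run made earlier
- Thursday's: left-handed substrate 0.20 M; right-handed substrate 0.20 M; partner 0.11 M; run made earlier
- flask: left-handed substrate 0.10 M; right-handed substrate 0.10 M; partner 0.110 M; time 6.0 d

| run | time / d | right-handed substrate / % | left-handed substrate / % | left-handed product / % |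
|---|---|---|---|---|
| Sunday's | 0.833 | 50 | 23 | 29 |
| Sunday's | 1.67 | 48 | 20 | 29 |
| Sunday's | 2.50 | 50 | 21 | 32 |
| Sunday's | 3.00 | 50 | 24 | 29 |
| Sunday's | 4.00 | 47 | 23 | 29 |
| Sunday's | 5.00 | 50 | 20 | 29 |
| Saturday's | 0.417 | 49 | 14 | 37 |
| Saturday's | 0.625 | 50 | 12 | 35 |
| Saturday's | 1.04 | 48 | 10 | 37 |
| Saturday's | 1.67 | 48 | 10 | 40 |
| Saturday's | 3.00 | 47 | 12 | 40 |
| Saturday's | 5.00 | 48 | 11 | 40 |
| Thursday's | 1.04 | 48 | 32 | 15 |
| Thursday's | 2.08 | 49 | 31 | 19 |
| Thursday's | 3.00 | 50 | 32 | 21 |
| Thursday's | 4.00 | 49 | 31 | 17 |
| Thursday's | 5.00 | 52 | 34 | 16 |

(scatter of a reading: 1.5 percentage points)

- free catalyst is single-handed; left-handed substrate and right-handed substrate are mirror images of each other, charged as a racemate, each of them at the stated concentration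
- steps under discussion: partner -> decomposed reagent; partner + free catalyst + right-handed substrate -> free catalyst + right-handed product; partner + free catalyst + left-handed substrate -> free catalyst + left-handed product; free catalyst -> spent catalyst

1. whether the excess of right-handed substrate over left-handed substrate among what is left of the two reaches 99% by 6.0 d (no / yes)
2. the highest excess of right-handed substrate over left-handed substrate among what is left of the two up to 6.0 d

I took the left-handed step as k[free catalyst][partner][left-handed substrate] and set aside both the right-handed step and the decomposition of partner. In that reckoning [partner] − [left-handed substrate] stays constant, and ln([partner]/[left-handed substrate]) grows by that difference times the time integral of k[free catalyst]. Sunday's charges and its last left-handed product, 29%, give 7.57 /M for that integral up to the stop, the dose.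

The flask has two extreme versions. With an endless dose, the left-handed substrate is the limiting reagent of this reckoning, since 0.110 M of partner exceeds its 0.10 M, and the reckoned excess reaches 100%. With no dose, the racemate stays and there is no excess. Sunday's stop places the real flask between them. Carrying Sunday's dose over, I reckoned that the ratio in the flask would rise from 1.10 to 1.19, so that [left-handed substrate] would end at 0.0536 M, and with the right-handed substrate at its charge my estimate of the excess was 30.2%, below 99%.

The forecast, from the three runs, said no and 29% (24% to 33%), on “a fixed catalytic "dose"”.

The simulation gave no and 30.0%; the flask ended with 53% of its left-handed substrate left and partner at 0%.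

    partner → decomposed reagent (k = 0.0630 /h)
    partner + free catalyst + right-handed substrate → free catalyst + right-handed product (k = 180 /M²/h)
    partner + free catalyst + left-handed substrate → free catalyst + left-handed product (k = 12000 /M²/h)
    free catalyst → spent catalyst (k = 0.0800 /h)

The same dose, reckoned on the neighbouring flask with 0.19 M of partner, puts the ratio at 3.76, which gives an estimated [left-handed substrate] of 0.0327 M and an estimated excess of 50.8%. The simulation of that neighbouring flask gave 51.3%, with 32% of its left-handed substrate left.

The numbers in the tables are simulated with made-up constants; noise was put on by code.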